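Percent made was the wrong unit for these runs, so I reckoned with the fraction of substrate left.

the same everywhere: substrate 0.066 M; precatalyst 3.6 mol%; added ligand 2.4 mM
- noon: coupling partner 0.67 equiv; run made earlier
- summer: coupling partner 1.5 equiv; run made earlier
- flask: coupling partner 1.00 equiv; time 2.5 h

- noon (time / min: target / %, substrate / %): 15.0: 0.5, 100.0; 30.0: 1.9, 98.8; 50.0: 3.7, 95.9; 60.0: 5.4, 94.5; 80.0: 8.7, 91.4; 90.0: 10.4, 89.2; 120: 15.9, 83.3
- summer (time / min: target / %, substrate / %): 15.0: 0.6, 99.3; 30.0: 2.4, 96.6; 50.0: 7.5, 92.5; 60.0: 9.5, 89.8; 80.0: 15.9, 83.6; 90.0: 19.0, 80.4; 120: 27.7, 71.1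

(scatter of a reading: 0.3 percentage points)



* concentration of target at 2.5 h, in M
* concentration of substrate at 2.5 h, in M
* concentration of coupling partner at 2.5 h, in M

The natural logarithm of one over that fraction reached 0.183 in the noon run at 120 min, and I called it the loss number. The summer run reached 0.341. A ratio of partner charges of 2.24 thus gave a ratio of loss numbers of 1.86, so I read the loss number as going with the partner charge to the power 0.774. That put the new flask at 0.249 at the same time.

Two versions of the flask could be done in the head. In the flat one, the flask kept its last slope, the noon slope 0.00228 min⁻¹ scaled likewise, which gave 0.342 and 71.0 % left. In the curved one, the loss number kept the summer run's growth, 3.17 times per doubling of time, which gave 0.361 and 69.7 % left. I took the flat version as my lower edge, since the summer slope as read was still rising, from 0.00369 min⁻¹ to 0.00410 min⁻¹. I took the curved one as my upper edge, as its growth came from the summer stretch between 60.0 min and 120 min, and I expected the flask to lie between them.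

The forecast, holding that “there is an induction period, probably catalyst activation”, gave 72.1 % substrate left, a little above my two edges, and 27.0 % target. Its range, 68.9 % to 75.3 %, held both edges.

    substrate + free catalyst → catalyst intermediate A (k = 340 L mol⁻¹ h⁻¹)
    coupling partner + catalyst intermediate A → catalyst intermediate B (k = 7900 L mol⁻¹ h⁻¹)
    catalyst intermediate B → catalyst intermediate C (k = 2400 h⁻¹)
    catalyst intermediate C ⇌ by-product + catalyst intermediate D (K = 0.120 M, k = 25.0 h⁻¹)
    catalyst intermediate D → free catalyst + target (k = 110 h⁻¹)
    free catalyst + added ligand ⇌ idle complex (K = 440 L mol⁻¹, k = 380 L mol⁻¹ h⁻¹)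
    coupling partner + precatalyst → free catalyst + spent reagent (k = 8.40 L mol⁻¹ h⁻¹)

The flask held 0.0195 M target, 0.0460 M substrate and 0.0444 M partner, so 70 % of its substrate and 67 % of its partner were left, a loss number of 0.361, beside my upper edge. In the flask the precatalyst's life against the charged partner was 1.80 h, shorter than the 2.5 h elapsed, and precatalyst still made up 30.3 % of the catalyst then, down from 51.8 % at 1.25 h. For the reading at 4.0 h, the noon loss number 0.183, scaled as before, gave edges of 0.622 and 0.790, and that flask stood between them at 0.749, with 47.3 % of its substrate left.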